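# Proposed total synthesis of CNP0226738.1 via a bromopyrone Diels–Alder reaction

## The problem

The target is a cis-fused eremophilane (eremophilane numbering throughout): ring A (C1–C5, C10) carries the trienoate on O3, a secondary methyl on C4 and the angular methyl on quaternary C5, and ring B (C5–C10) carries a C9 carbinol beside a C8 ketone that is conjugated with a tetrasubstituted exocyclic C7=C11 alkene bearing C13H3 and, on the ketone side (Z), C12H2OH. Five stereocentres must be set, four of them contiguous in ring A around the quaternary carbon, with O3 and the C10–C9 bond cis-1,4 on one face and the two methyls cis on the other. Control can flow from ring A to ring B but not back: with C10 fixed, C9 should follow from Felkin–Anh addition to a C9 aldehyde and is also expected to be the thermodynamic epimer, so the ring A tetrad must be made first and in one absolute sense. The (Z)-γ-hydroxy enone is formally the hydrate of a furan and reverts to it with acid, the C9/C8 α-ketol can epimerise or transpose with base, and the trienoate does not tolerate hydrogenation, ozone, organometallics or strong base. Three hydroxyls (O3, O9, O12) must be kept apart and only O3 acylated. The enabling feature is that the cis-1,4 pair O3/C9 can be the two ends of a lactone bridge over a boat-shaped ring A, with the cis C4/C5 methyls and the C6 branch on the C4–C5 edge; this is the adduct of a 2-pyrone (C10=C1–C2=C3, ring O–C=O as O3–C9) with (E)-2-methylbut-2-enal, bromine standing in for the C10 hydrogen. The Z alkene with C12 syn to O8 is likewise the imprint of a furan, which fixes the geometry by a ring.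

## Retrosynthesis

**26 ⇒ 25 ⇒ 23 (unveiling the hydroxy enone).** The O9 silyl ether of 25 is removed last. The C12 alcohol of 25 is traced to keto enal 24 and this to furan ester 23, so the C8=O/C12–O pair is rejoined as the furan oxygen. An aldol–dehydration route to the tetrasubstituted alkene would give E/Z mixtures, whereas the furan ring forces C12 to the O8 side. The furan is also a robust mask during acylation. The forward reaction must oxidise the furan in the presence of the triene and reduce the aldehyde in the presence of the C8 ketone.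

**23 ⇒ 17 + 21 (ester C–O bond).** Cutting the O3–acyl bond removes the fragile trienoate from every earlier step. Furan alcohol 17 has a single free hydroxyl, because O9 is silylated and O12 does not yet exist, so no selectivity is asked of the acylation (via mixed anhydride 22).

**21 ⇒ 20 ⇒ 18 + 19 (acid side chain).** The C4=C5 alkene of the acid is cut to (E)-non-3-en-2-one 18 and triethyl 4-phosphonocrotonate 19, both commercial. The olefination must favour the 4E isomer; the rest of the geometry is bought.

**17 ⇒ 16 ⇒ 14 + 15 (furan annulation).** The C7–C11 bond and the O–C8 bond are cut. The C11–C13 unit arrives as silylated hydroxyacetone 15 by aldol addition to the C7 enolate of ketone 14, and acid closes and aromatises. This is preferred to a nitroalkene Michael/Nef sequence because 15 is a stable commercial ketone and the closure needs only mild acid. The enolate must form on the C7 side, away from the silyloxy-bearing C9.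

**14 ⇒ 13 ⇒ 12 ⇒ 11 (ring B).** The C6–C7 bond is cut as an intramolecular aldol condensation of keto lactol 12, followed by hydrogenation of enone 13. The C6 aldehyde is used exactly as the dienophile delivers it, which speaks against closing ring B at C8–C9 or by metathesis. The precursor 11 is monocyclic in the carbocyclic sense.

**11 ⇒ 10 ⇒ 7 + 8 (C8–C9 bond).** The acetyl unit C7–C8 is added to aldehyde 7 as 1-ethoxyvinyllithium 9 (from ethyl vinyl ether 8). This gives the α-hydroxy methyl ketone after hydrolysis without an ozonolysis. C10 must control C9 through Felkin–Anh addition, and O9 is then the only hydroxyl to silylate.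

**7 ⇒ 6 ⇒ 5 (telling C6 from C9 and O3 from O9).** Lactone aldehyde 5 has two carbonyl carbons and one masked hydroxyl. Acid methanolysis turns C9 into a methyl ester and ties O3 to C6 as a bridged methyl acetal (6), and partial reduction gives 7. One operation therefore differentiates both carbons and protects O3 without a separate protecting group.

**5 ⇒ 4 ⇒ 3 (adjusting the adduct).** The C1=C2 alkene and the bridgehead bromine of 3 are removed by hydrogenation and radical reduction. Both are done while the lactone bridge still locks C10.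

**3 ⇒ 1 + 2 (key disconnection).** The C3–C4 and C5–C10 bonds are cut to 3-bromo-2H-pyran-2-one 1 and (E)-2-methylbut-2-enal 2. No other cut makes the quaternary carbon and its three neighbours in one step from two commercial compounds. The forward reaction must deliver the regiochemistry with C5 next to the brominated terminus, the formyl group over the lactone bridge, and one enantiomer. The last is asked of the N-protonated bis(trifluoromethylsulfonyl)imide salt of (R)-3,3-diphenyl-1-(2-methylphenyl)tetrahydro-1H,3H-pyrrolo[1,2-c][1,3,2]oxazaborole (written cat-B below).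

## Roads not taken

Alternative 1: enyne metathesis and 1,4-dioxygenation.
- Cut: C7=C8 and C11=C12, so ring B comes from enyne A2.
- Forward key step: second-generation Grubbs catalyst under ethylene closes A2 to the 1-isopropenylcyclohexene A1. Singlet oxygen cycloaddition and Kornblum–DeLaMare opening would then give the 8-oxo-12-hydroxy Z-enone directly.
- Merits: this end game is shorter than the furan detour and the Z geometry is again ring-enforced. In this respect it is better than the chosen plan.
- Weak points: A2 already contains all five stereocentres, so the hard part (quaternary C5 between C4 and C10, cis-1,4 O3/C9) is moved upstream, not solved. The diene of A1 has many allylic hydrogens open to the ene reaction. Base opening of the endoperoxide can remove a C12 hydrogen as easily as the hindered C8 hydrogen, which would give the reversed redox pattern.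
- Comparison: the chosen plan makes ring A with four stereocentres in one step and has C8 as a ketone throughout.

Alternative 2: anionic oxy-Cope of a bicyclo[2.2.2]octenol.
- Cut: C5–C6, with a temporary C3–C8 bond in the bridged alcohol A4.
- Forward key step: KH with 18-crown-6 turns A4 into its alkoxide, whose [3,3] shift gives the cis-fused octalone A3 as its C7–C8 enolate.
- Merits: the rearrangement is well precedented, which is a clear advantage over the untested key step here. It sets C5 and C10 reliably and delivers a regiodefined enolate that could be used at C7.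
- Weak points: C3 arrives as an enol ether and C4 as an sp2 carbon, so both must be set later on a mobile cis-decalin. C9 is a bare methylene whose hydroxylation must compete with C7. The absolute configuration needs a separate asymmetric entry to A4.
- Comparison: the chosen plan creates C3, C4, C5 and C10 together and has C9 already attached at the right oxidation level.

Alternative 3: reductive β,β-coupling of two enones.
- Cut: C1–C10, closing ring A from the bis-enone A6.
- Forward key step: SmI2 (divalent samarium) with HMPA and t-BuOH reduces the vinyl ketone of A6 to its β-radical, which adds to C10 to give the cis-fused dione A5.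
- Merits: the bicyclic core is reached quickly, probably in fewer steps than here, with ketones at C3 and C8.
- Weak points: the vinyl ketone can polymerise or simply be reduced. C4 sits α to a ketone and must be set, together with quaternary C5, in acyclic A6 by separate asymmetric chemistry. The two ketones of A5 must be told apart and C3 reduced selectively. C9 oxygenation is again missing.
- Comparison: the chosen plan needs no ketone differentiation and takes the C4/C5 relation from the alkene geometry of a commercial enal.

Key step: step 1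

**Assumptions.**
- The facial sense of cat-B toward 2 is taken from the formyl C–H···O binding model for α-substituted enals, which predicts attack on the Cα-si face with the (R)-catalyst. If the sense is the reverse with the pyrone, the (S)-catalyst is used and nothing else changes.
- Compounds 6, 7, 10, 11 and 12 are epimer mixtures at the acetal (lactol) carbon C6, and 16 is a mixture at C7/C11. These centres vanish in steps 8 and 11 and are left unspecified in the SMILES.

## Route

Step 1
Reactants: 1 3-bromo-2H-pyran-2-one; 2 (E)-2-methylbut-2-enal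
Product: 3 (1R,4R,7R,8S)-4-bromo-7,8-dimethyl-3-oxo-2-oxabicyclo[2.2.2]oct-5-ene-8-carbaldehyde
Conditions: (R)-3,3-diphenyl-1-(2-methylphenyl)tetrahydro-1H,3H-pyrrolo[1,2-c][1,3,2]oxazaborole (20 mol %), HN(SO2CF3)2 (20 mol %), 2 (3 equiv), CH2Cl2, −40 → −10 °C
Reagents that add atoms: none
Why: Proposed new method: the N-protonated oxazaborolidine binds the formyl oxygen of s-trans 2 (formyl C–H to ring-oxygen contact), lowers its LUMO and lets the weakly nucleophilic pyrone add in a concerted, asynchronous [4+2], suprafacial on both partners, in which the C3–C4 bond (pyrone C6 to enal β-carbon) runs ahead of C5–C10. The closest known reaction types are the thermal additions of 3-bromo-2-pyrone to acrylate-type dienophiles, which give isolable bridged lactones, and oxazaborolidinium-catalysed Diels–Alder reactions of α-methyl enals with simple dienes. Ring A is closed by the cycloaddition itself as the boat of a 2-oxabicyclo[2.2.2]octene, the O3–C9 lactone remaining as the third bridge because CO2 is not lost below room temperature. C3 and C10 are fixed relative to each other by that bridge (cis-1,4), and C4 and C5 by the E geometry of 2 (methyls cis). The two pairs are related by the orientation with the formyl group over the lactone bridge and the methyls under the forming alkene, which is the usual preference of α-methyl enals and the selectivity most at risk. The absolute sense comes from attack on the enal face not covered by the catalyst phenyl group. The required regiochemistry (C5 bonded to the brominated terminus) rests on the larger HOMO coefficient at the oxygen-bearing terminus of the 3-bromopyrone meeting the β-carbon of the activated enal, the sense seen thermally with monosubstituted dienophiles. Bromine raises the diene reactivity and is exchanged for hydrogen in step 2.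

Step 2
Reactants: 3 (1R,4R,7R,8S)-4-bromo-7,8-dimethyl-3-oxo-2-oxabicyclo[2.2.2]oct-5-ene-8-carbaldehyde
Product: 4 (1R,4S,7R,8R)-7,8-dimethyl-3-oxo-2-oxabicyclo[2.2.2]oct-5-ene-8-carbaldehyde
Conditions: Bu3SnH (1.5 equiv, 0.3 M), AIBN (cat.), benzene, 80 °C
Reagents that add atoms: none
Why: Radical chain dehalogenation: the pyramidal bridgehead radical cannot invert and takes hydrogen from Bu3SnH with retention by necessity, so C10 keeps its configuration; a 1,2-formyl shift is disfavoured because the bridgehead orbital cannot align with the neighbouring carbonyl and because the stannane is kept concentrated.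

Step 3
Reactants: 4 (1R,4S,7R,8R)-7,8-dimethyl-3-oxo-2-oxabicyclo[2.2.2]oct-5-ene-8-carbaldehyde
Product: 5 (1R,4S,5R,6R)-5,6-dimethyl-3-oxo-2-oxabicyclo[2.2.2]octane-5-carbaldehyde
Conditions: H2 (1 atm), Pd/C (10 wt %), EtOAc, rt
Reagents that add atoms: none
Why: Heterogeneous hydrogenation of the unhindered disubstituted alkene; the neopentyl aldehyde and the lactone are inert under these conditions and no stereocentre is formed.

Step 4
Reactants: 5 (1R,4S,5R,6R)-5,6-dimethyl-3-oxo-2-oxabicyclo[2.2.2]octane-5-carbaldehyde
Product: 6 methyl (1R,2S,5R,8R)-7-methoxy-1,8-dimethyl-6-oxabicyclo[3.2.1]octane-2-carboxylate (C9 methyl ester; O3 bridged to C6 as methyl acetal)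
Conditions: CSA (10 mol %), HC(OMe)3, MeOH, 50 °C; then toluene, 60 °C (removal of MeOH)
Reagents that add atoms: methanol, CO; trimethyl orthoformate, COC(OC)OC
Why: Acid-catalysed methanolysis of the strained boat lactone gives the methyl ester and frees O3–H, which is captured by the C6 oxocarbenium ion as a five-membered mixed acetal (O3 and C6 are cis-1,3); this tells C9 from C6 and masks O3 in one operation, and the equatorial ester at C10 has no drive to epimerise.

Step 5
Reactants: 6 methyl (1R,2S,5R,8R)-7-methoxy-1,8-dimethyl-6-oxabicyclo[3.2.1]octane-2-carboxylate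
Product: 7 (1R,2S,5R,8R)-7-methoxy-1,8-dimethyl-6-oxabicyclo[3.2.1]octane-2-carbaldehyde
Conditions: i-Bu2AlH (1.1 equiv), CH2Cl2, −78 °C; aq. potassium sodium tartrate
Reagents that add atoms: none
Why: Low-temperature i-Bu2AlH reduction stops at the aluminium hemiacetal of the hindered α-branched ester and releases the aldehyde on work-up; the formyl group is equatorial on the locked chair, so C10 is configurationally safe, and the acetal is untouched.

Step 6
Reactants: 7 (1R,2S,5R,8R)-7-methoxy-1,8-dimethyl-6-oxabicyclo[3.2.1]octane-2-carbaldehyde; 8 ethyl vinyl ether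
Product: 10 (1R)-2-ethoxy-1-[(1R,2S,5R,8R)-7-methoxy-1,8-dimethyl-6-oxabicyclo[3.2.1]octan-2-yl]prop-2-en-1-ol, via 1-ethoxyvinyllithium 9 (not isolated)
Conditions: 8, t-BuLi, THF, −78 → 0 °C; then 7, −78 °C; aq. NaHCO3
Reagents that add atoms: none
Why: 1-Ethoxyvinyllithium is an acetyl anion equivalent that adds to aldehydes at −78 °C and brings C7 and C8; Felkin–Anh addition anti to the quaternary C5 and past the C10 hydrogen should give the (9R)-carbinol, and no free alkoxide is present to impose chelation.

Step 7
Reactants: 10 (1R)-2-ethoxy-1-[(1R,2S,5R,8R)-7-methoxy-1,8-dimethyl-6-oxabicyclo[3.2.1]octan-2-yl]prop-2-en-1-ol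
Product: 11 tert-butyldimethylsilyl ether of 10 at O9
Conditions: TBSOTf, 2,6-lutidine, CH2Cl2, −78 → 0 °C
Reagents that add atoms: tert-butyldimethylsilyl trifluoromethanesulfonate, CC(C)(C)[Si](C)(C)OS(=O)(=O)C(F)(F)F
Why: Silyl triflate with 2,6-lutidine silylates hindered secondary alcohols faster than it touches the enol ether; O9 is the only free hydroxyl, and the TBS group withstands the acid and base to come and leaves with fluoride at the end.

Step 8
Reactants: 11 tert-butyldimethylsilyl ether of 10 at O9
Product: 13 (1R,4aR,5R,6R,8aS)-1-[(tert-butyldimethylsilyl)oxy]-6-hydroxy-4a,5-dimethyl-4a,5,6,7,8,8a-hexahydronaphthalen-2(1H)-one, via keto lactol 12 (not isolated)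
Conditions: 1 M HCl, THF, 0 °C → rt; then KOH, MeOH, rt
Reagents that add atoms: water, O
Why: Aqueous acid hydrolyses the enol ether to the methyl ketone and the methyl acetal to the lactol, the α-keto silyl ether being deactivated toward acid cleavage; base then opens the lactol and the methyl ketone enolate (C7) closes ring B on the C6 aldehyde by intramolecular aldol condensation, cis-fused because C6 and C9 are cis on ring A; C9 is epimerisable here, but the wanted epimer has the silyloxy group pseudo-equatorial and clear of the axial C4 branch, so equilibration should work in the right direction.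

Step 9
Reactants: 13 (1R,4aR,5R,6R,8aS)-1-[(tert-butyldimethylsilyl)oxy]-6-hydroxy-4a,5-dimethyl-4a,5,6,7,8,8a-hexahydronaphthalen-2(1H)-one
Product: 14 (1R,4aR,5R,6R,8aS)-1-[(tert-butyldimethylsilyl)oxy]-6-hydroxy-4a,5-dimethyloctahydronaphthalen-2(1H)-one
Conditions: H2 (1 atm), Pd/C (10 wt %), EtOAc, rt
Reagents that add atoms: none
Why: Hydrogenation of the disubstituted enone alkene; the ketone, the silyl ether and the free O3–H are unaffected and no stereocentre is formed.

Step 10
Reactants: 14 (1R,4aR,5R,6R,8aS)-1-[(tert-butyldimethylsilyl)oxy]-6-hydroxy-4a,5-dimethyloctahydronaphthalen-2(1H)-one; 15 1-[(tert-butyldimethylsilyl)oxy]propan-2-one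
Product: 16 (1R,4aR,5R,6R,8aS)-1-[(tert-butyldimethylsilyl)oxy]-3-{1-[(tert-butyldimethylsilyl)oxy]-2-hydroxypropan-2-yl}-6-hydroxy-4a,5-dimethyloctahydronaphthalen-2(1H)-one (diastereomer mixture at C7 and C11)
Conditions: LiN(i-Pr)2 (2.2 equiv), THF, −78 °C; ZnCl2; 15, −78 → −40 °C; aq. NH4Cl
Reagents that add atoms: none
Why: Two equivalents of amide base give the O3 alkoxide and the kinetic enolate on the methylene side (C7), away from the silyloxy-bearing C9; the zinc enolate adds to the ketone carbonyl of 15 (aldol addition), forming C7–C11 and bringing C12 and C13; both new stereocentres are lost in step 11.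

Step 11
Reactants: 16 aldol adduct (diastereomer mixture)
Product: 17 (4aR,5R,6R,8aS,9R)-9-[(tert-butyldimethylsilyl)oxy]-3,4a,5-trimethyl-4,4a,5,6,7,8,8a,9-octahydronaphtho[2,3-b]furan-6-ol
Conditions: CSA (0.2 equiv), MeOH/CH2Cl2, 0 °C → rt; then Et3N
Reagents that add atoms: none
Why: Mild acid removes the primary silyl ether selectively; the freed C12–OH adds to the C8 ketone and the hemiketal loses two molecules of water to the aromatic furan (cyclodehydration of a γ-hydroxy ketone, Paal–Knorr type); the hindered secondary silyl ether at C9 cleaves far more slowly, and the furan fixes C12 on the O8 side of C7=C11.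

Step 12
Reactants: 18 (E)-non-3-en-2-one; 19 triethyl 4-phosphonocrotonate
Product: 20 ethyl (2E,4E,6E)-5-methyldodeca-2,4,6-trienoate
Conditions: 19, LiN(SiMe3)2, THF, −78 °C; then 18, −78 °C → rt
Reagents that add atoms: none
Why: Horner–Wadsworth–Emmons olefination of the methyl ketone with the vinylogous phosphonate anion; the 2E alkene comes with the reagent, the new trisubstituted alkene should form mainly E (alkenyl group trans to the ester chain), and the minor 4Z isomer is removed by chromatography.

Step 13
Reactants: 20 ethyl (2E,4E,6E)-5-methyldodeca-2,4,6-trienoate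
Product: 21 (2E,4E,6E)-5-methyldodeca-2,4,6-trienoic acid
Conditions: LiOH, THF/MeOH/H2O, rt; then 1 M HCl to pH 3
Reagents that add atoms: lithium hydroxide, [Li+].[OH-]
Why: Saponification of the conjugated ethyl ester at room temperature; hydroxide does not add to the substituted trienoate and the alkene geometry is unchanged.

Step 14
Reactants: 17 (4aR,5R,6R,8aS,9R)-9-[(tert-butyldimethylsilyl)oxy]-3,4a,5-trimethyl-4,4a,5,6,7,8,8a,9-octahydronaphtho[2,3-b]furan-6-ol; 21 (2E,4E,6E)-5-methyldodeca-2,4,6-trienoic acid
Product: 23 (4aR,5R,6R,8aS,9R)-9-[(tert-butyldimethylsilyl)oxy]-3,4a,5-trimethyl-4,4a,5,6,7,8,8a,9-octahydronaphtho[2,3-b]furan-6-yl (2E,4E,6E)-5-methyldodeca-2,4,6-trienoate, via mixed anhydride 22 (not isolated)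
Conditions: 21, 2,4,6-Cl3C6H2COCl, Et3N, toluene, rt; then 17, DMAP, rt
Reagents that add atoms: none
Why: Yamaguchi esterification: the mixed anhydride acylates the only free hydroxyl, the equatorial O3–H, under DMAP catalysis; furan and silyl ether are inert to these basic conditions and C3 keeps its configuration because only the acyl–oxygen bond is formed.

Step 15
Reactants: 23 furan ester
Product: 25 (1R,2R,4aS,5R,8aR)-5-[(tert-butyldimethylsilyl)oxy]-7-[(Z)-1-hydroxypropan-2-ylidene]-1,8a-dimethyl-6-oxodecahydronaphthalen-2-yl (2E,4E,6E)-5-methyldodeca-2,4,6-trienoate, via keto enal 24 (not isolated)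
Conditions: dimethyldioxirane (1.1 equiv, acetone), CH2Cl2, −78 → −30 °C; evaporate at 0 °C; NaBH4, MeOH/CH2Cl2, −78 °C
Reagents that add atoms: dimethyldioxirane, CC1(C)OO1
Why: The dioxirane epoxidises the electron-rich furan far faster than the electron-poor trienoate and the epoxide opens to the cis-enedione, so C12 stays on the side of O8 (Z); after removal of acetone in the cold, NaBH4 at −78 °C should reduce the unhindered conjugated aldehyde in 1,2-fashion before the tetrasubstituted, silyloxy-flanked C8 ketone or the ester can react; O9 is silylated so that no pyranone hemiacetal (Achmatowicz-type closure) can form.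

Step 16
Reactants: 25 O9-silylated hydroxy enone ester
Product: 26 (1R,2R,4aS,5R,8aR)-5-hydroxy-7-[(Z)-1-hydroxypropan-2-ylidene]-1,8a-dimethyl-6-oxodecahydronaphthalen-2-yl (2E,4E,6E)-5-methyldodeca-2,4,6-trienoate (target)
Conditions: HF·pyridine, pyridine, THF, 0 °C → rt
Reagents that add atoms: none
Why: Fluoride-mediated desilylation; α-keto silyl ethers cleave readily with fluoride, the trienoate is inert, and the pyridine buffer keeps the medium from promoting cyclodehydration of the γ-hydroxy enone.

## Compound list

1 | 3-bromo-2H-pyran-2-one | O=C1OC=CC=C1Br | starting material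
2 | (E)-2-methylbut-2-enal | C/C=C(\C)C=O | starting material
3 | (1R,4R,7R,8S)-4-bromo-7,8-dimethyl-3-oxo-2-oxabicyclo[2.2.2]oct-5-ene-8-carbaldehyde | O=C1O[C@@H]2C=C[C@@]1(Br)[C@](C)(C=O)[C@H]2C | intermediate
4 | (1R,4S,7R,8R)-7,8-dimethyl-3-oxo-2-oxabicyclo[2.2.2]oct-5-ene-8-carbaldehyde | O=C1O[C@@H]2C=C[C@H]1[C@](C)(C=O)[C@H]2C | intermediate
5 | (1R,4S,5R,6R)-5,6-dimethyl-3-oxo-2-oxabicyclo[2.2.2]octane-5-carbaldehyde | O=C1O[C@@H]2CC[C@H]1[C@](C)(C=O)[C@H]2C | intermediate
6 | methyl (1R,2S,5R,8R)-7-methoxy-1,8-dimethyl-6-oxabicyclo[3.2.1]octane-2-carboxylate (C7 epimers) | O1[C@@H]2CC[C@H](C(=O)OC)[C@](C)(C1OC)[C@H]2C | intermediate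
7 | (1R,2S,5R,8R)-7-methoxy-1,8-dimethyl-6-oxabicyclo[3.2.1]octane-2-carbaldehyde (C7 epimers) | O1[C@@H]2CC[C@H](C=O)[C@](C)(C1OC)[C@H]2C | intermediate
8 | ethyl vinyl ether | C=COCC | starting material
9 | 1-ethoxyvinyllithium | [Li]C(=C)OCC | intermediate (not isolated)
10 | (1R)-2-ethoxy-1-[(1R,2S,5R,8R)-7-methoxy-1,8-dimethyl-6-oxabicyclo[3.2.1]octan-2-yl]prop-2-en-1-ol | O1[C@@H]2CC[C@H]([C@@H](O)C(=C)OCC)[C@](C)(C1OC)[C@H]2C | intermediate
11 | tert-butyldimethylsilyl ether of 10 at O9 | O1[C@@H]2CC[C@H]([C@@H](O[Si](C)(C)C(C)(C)C)C(=C)OCC)[C@](C)(C1OC)[C@H]2C | intermediate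
12 | (1R)-1-[(tert-butyldimethylsilyl)oxy]-1-[(1R,2S,5R,8R)-7-hydroxy-1,8-dimethyl-6-oxabicyclo[3.2.1]octan-2-yl]propan-2-one (keto lactol) | O1[C@@H]2CC[C@H]([C@@H](O[Si](C)(C)C(C)(C)C)C(C)=O)[C@](C)(C1O)[C@H]2C | intermediate (not isolated)
13 | (1R,4aR,5R,6R,8aS)-1-[(tert-butyldimethylsilyl)oxy]-6-hydroxy-4a,5-dimethyl-4a,5,6,7,8,8a-hexahydronaphthalen-2(1H)-one | O[C@@H]1CC[C@@H]2[C@@H](O[Si](C)(C)C(C)(C)C)C(=O)C=C[C@]2(C)[C@H]1C | intermediate
14 | (1R,4aR,5R,6R,8aS)-1-[(tert-butyldimethylsilyl)oxy]-6-hydroxy-4a,5-dimethyloctahydronaphthalen-2(1H)-one | O[C@@H]1CC[C@@H]2[C@@H](O[Si](C)(C)C(C)(C)C)C(=O)CC[C@]2(C)[C@H]1C | intermediate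
15 | 1-[(tert-butyldimethylsilyl)oxy]propan-2-one | CC(=O)CO[Si](C)(C)C(C)(C)C | starting material
16 | aldol adduct of 14 and 15 at C7 (diastereomer mixture at C7 and C11) | O[C@@H]1CC[C@@H]2[C@@H](O[Si](C)(C)C(C)(C)C)C(=O)C(C(C)(O)CO[Si](C)(C)C(C)(C)C)C[C@]2(C)[C@H]1C | intermediate
17 | (4aR,5R,6R,8aS,9R)-9-[(tert-butyldimethylsilyl)oxy]-3,4a,5-trimethyl-4,4a,5,6,7,8,8a,9-octahydronaphtho[2,3-b]furan-6-ol | O[C@@H]1CC[C@@H]2[C@@H](O[Si](C)(C)C(C)(C)C)c3occ(C)c3C[C@]2(C)[C@H]1C | intermediate
18 | (E)-non-3-en-2-one | CCCCC/C=C/C(C)=O | starting material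
19 | triethyl 4-phosphonocrotonate | CCOC(=O)/C=C/CP(=O)(OCC)OCC | starting material
20 | ethyl (2E,4E,6E)-5-methyldodeca-2,4,6-trienoate | CCCCC/C=C/C(C)=C/C=C/C(=O)OCC | intermediate
21 | (2E,4E,6E)-5-methyldodeca-2,4,6-trienoic acid | CCCCC/C=C/C(C)=C/C=C/C(=O)O | intermediate
22 | (2E,4E,6E)-5-methyldodeca-2,4,6-trienoic 2,4,6-trichlorobenzoic anhydride | CCCCC/C=C/C(C)=C/C=C/C(=O)OC(=O)c1c(Cl)cc(Cl)cc1Cl | intermediate (not isolated)
23 | (4aR,5R,6R,8aS,9R)-9-[(tert-butyldimethylsilyl)oxy]-3,4a,5-trimethyl-4,4a,5,6,7,8,8a,9-octahydronaphtho[2,3-b]furan-6-yl (2E,4E,6E)-5-methyldodeca-2,4,6-trienoate | CCCCC/C=C/C(C)=C/C=C/C(=O)O[C@@H]1CC[C@@H]2[C@@H](O[Si](C)(C)C(C)(C)C)c3occ(C)c3C[C@]2(C)[C@H]1C | intermediate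
24 | (1R,2R,4aS,5R,8aR)-5-[(tert-butyldimethylsilyl)oxy]-1,8a-dimethyl-6-oxo-7-[(Z)-1-oxopropan-2-ylidene]decahydronaphthalen-2-yl (2E,4E,6E)-5-methyldodeca-2,4,6-trienoate (keto enal) | CCCCC/C=C/C(C)=C/C=C/C(=O)O[C@@H]1CC[C@@H]2[C@@H](O[Si](C)(C)C(C)(C)C)C(=O)/C(=C(/C)C=O)C[C@]2(C)[C@H]1C | intermediate (not isolated)
25 | (1R,2R,4aS,5R,8aR)-5-[(tert-butyldimethylsilyl)oxy]-7-[(Z)-1-hydroxypropan-2-ylidene]-1,8a-dimethyl-6-oxodecahydronaphthalen-2-yl (2E,4E,6E)-5-methyldodeca-2,4,6-trienoate | CCCCC/C=C/C(C)=C/C=C/C(=O)O[C@@H]1CC[C@@H]2[C@@H](O[Si](C)(C)C(C)(C)C)C(=O)/C(=C(/C)CO)C[C@]2(C)[C@H]1C | intermediate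
26 | (1R,2R,4aS,5R,8aR)-5-hydroxy-7-[(Z)-1-hydroxypropan-2-ylidene]-1,8a-dimethyl-6-oxodecahydronaphthalen-2-yl (2E,4E,6E)-5-methyldodeca-2,4,6-trienoate | CCCCC/C=C/C(C)=C/C=C/C(=O)O[C@@H]1CC[C@@H]2[C@@H](O)C(=O)/C(=C(/C)CO)C[C@]2(C)[C@H]1C | target

## Step count and least certain steps

Total: 16 steps. Longest linear sequence: 14 steps (steps 1–11 and 14–16); steps 12 and 13 form the side branch.

**Step 1 (key step, proposed new method).** Three things are most likely to go wrong. The catalyst may not turn over, because the pyrone carbonyl and the product lactone compete with the enal for boron, or because the pyrone is too poor a diene at the temperatures where the catalyst is selective. The formyl-over-bridge orientation may erode toward the formyl-over-alkene mode. The facial selectivity may be poor. The fallback uses known chemistry and sets out from 1 and 2, which are combined without catalyst (excess 2, 90–100 °C in a sealed vessel, or 10–12 kbar at room temperature). Thermal and high-pressure cycloadditions of 3-bromo-2-pyrone with electron-poor alkenes are established and give isolable bridged lactones. After chromatographic removal of diastereomers this should give the racemic adduct, that is 3 together with its enantiomer ent-3 F1. Preparative chromatography on a chiral stationary phase then separates F1 from 3, where the route is rejoined.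

**Step 6.** The risk is poor facial selectivity in the addition, since the Felkin preference rests only on quaternary C5 against the C1 methylene, or enolisation of the aldehyde by the basic vinyllithium. The fallback replaces kinetic by thermodynamic control and sets out from 7. The addition product is taken on as a mixture of 10 and its C9 epimer 9-epi-10 F2. Silylation as in step 7 gives, beside 11, the epimeric silyl ether 9-epi-11 F3. Under the acid and base of step 8, F3 passes through the epimeric keto lactol 9-epi-12 F4 to the epimeric enone 9-epi-13 F5. The α-silyloxy ketone of F5 is then equilibrated through its C8–C9 enolate (DBU, toluene, or prolonged KOH/MeOH) to the epimer with the pseudo-equatorial silyloxy group, which is 13, where the route is rejoined.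

**Step 11 (with step 10).** The risk is retro-aldol cleavage of 16, or loss of the C9 silyl ether and ionisation at the furfuryl C9–O bond under the acid needed for desilylation and cyclodehydration. The fallback builds the furan by a different bond construction and sets out from 14. The C7 lithium enolate (LiN(i-Pr)2, THF, −78 °C) is added to (E)-1-nitroprop-1-ene to give the γ-nitro ketone F6, which is 14 carrying a 1-nitropropan-2-yl group on C7. The nitronate of F6 (NaOMe, MeOH) is ozonised at −78 °C and reduced with Me2S (Nef reaction) to the γ-keto aldehyde F7, which is 14 carrying a 1-oxopropan-2-yl group on C7. F7 closes to the furan with pyridinium p-toluenesulfonate in CH2Cl2 (Paal–Knorr), giving 17, where the route is rejoined.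

**Step 15.** The risks are competing oxidation of the triene, Z to E isomerisation of the keto enal before reduction, and 1,4- or over-reduction at C8. The fallback reorders the end game so that the triene is absent during the redox steps, and sets out from 17. Dimethyldioxirane opens the furan to the 3-hydroxy keto enal F8, which is not isolated, and NaBH4 at −78 °C reduces it to the 3,12-dihydroxy enone F9. The primary allylic hydroxyl of F9 is silylated selectively (TBSCl, imidazole) to the 12-O-silyl ether F10. Yamaguchi acylation of O3 of F10 with 21, through 22, gives the bis-silyl ester F11. HF·pyridine removes both silyl groups from F11 and gives 26.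

**Step 16.** The risk is cyclodehydration of the liberated γ-hydroxy enone back to a furan under the acidic fluoride source, or epimerisation and ketol transposition at C9 if a basic fluoride has to be used. The fallback uses a protecting group that leaves under neutral nucleophilic conditions and sets out from 23. Desilylation at the robust furan stage (HF·pyridine) gives the 9-hydroxy furan ester F12. Chloroacetic anhydride and pyridine convert F12 into the 9-chloroacetate F13. Dimethyldioxirane opens the furan of F13 to the chloroacetate keto enal F14, which is not isolated, and LiAlH(O-t-Bu)3 at −78 °C reduces it to the target 9-chloroacetate F15. Thiourea and NaHCO3 in ethanol remove the chloroacetate from F15 and give 26.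

## Further compounds

F1 | step 1 | ent-3, (1S,4S,7S,8R)-4-bromo-7,8-dimethyl-3-oxo-2-oxabicyclo[2.2.2]oct-5-ene-8-carbaldehyde | O=C1O[C@H]2C=C[C@]1(Br)[C@@](C)(C=O)[C@@H]2C
F2 | step 6 | 9-epi-10, (1S)-2-ethoxy-1-[(1R,2S,5R,8R)-7-methoxy-1,8-dimethyl-6-oxabicyclo[3.2.1]octan-2-yl]prop-2-en-1-ol | O1[C@@H]2CC[C@H]([C@H](O)C(=C)OCC)[C@](C)(C1OC)[C@H]2C
F3 | step 6 | 9-epi-11, tert-butyldimethylsilyl ether of F2 | O1[C@@H]2CC[C@H]([C@H](O[Si](C)(C)C(C)(C)C)C(=C)OCC)[C@](C)(C1OC)[C@H]2C
F4 | step 6 | 9-epi-12, epimeric keto lactol (not isolated) | O1[C@@H]2CC[C@H]([C@H](O[Si](C)(C)C(C)(C)C)C(C)=O)[C@](C)(C1O)[C@H]2C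
F5 | step 6 | 9-epi-13, (1S,4aR,5R,6R,8aS)-1-[(tert-butyldimethylsilyl)oxy]-6-hydroxy-4a,5-dimethyl-4a,5,6,7,8,8a-hexahydronaphthalen-2(1H)-one | O[C@@H]1CC[C@@H]2[C@H](O[Si](C)(C)C(C)(C)C)C(=O)C=C[C@]2(C)[C@H]1C
F6 | step 11 | 7-(1-nitropropan-2-yl)-14, γ-nitro ketone (diastereomer mixture at C7 and C11) | O[C@@H]1CC[C@@H]2[C@@H](O[Si](C)(C)C(C)(C)C)C(=O)C(C(C)C[N+](=O)[O-])C[C@]2(C)[C@H]1C
F7 | step 11 | 7-(1-oxopropan-2-yl)-14, γ-keto aldehyde (diastereomer mixture at C7 and C11) | O[C@@H]1CC[C@@H]2[C@@H](O[Si](C)(C)C(C)(C)C)C(=O)C(C(C)C=O)C[C@]2(C)[C@H]1C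
F8 | step 15 | 3-hydroxy keto enal, (2Z)-2-[(1R,4aS,7R,8R,8aR)-1-[(tert-butyldimethylsilyl)oxy]-7-hydroxy-8,8a-dimethyl-2-oxooctahydronaphthalen-3(2H)-ylidene]propanal (not isolated) | O[C@@H]1CC[C@@H]2[C@@H](O[Si](C)(C)C(C)(C)C)C(=O)/C(=C(/C)C=O)C[C@]2(C)[C@H]1C
F9 | step 15 | 3,12-dihydroxy enone, O9-silylated deacyl target | O[C@@H]1CC[C@@H]2[C@@H](O[Si](C)(C)C(C)(C)C)C(=O)/C(=C(/C)CO)C[C@]2(C)[C@H]1C
F10 | step 15 | 12-O-silyl ether of F9 | O[C@@H]1CC[C@@H]2[C@@H](O[Si](C)(C)C(C)(C)C)C(=O)/C(=C(/C)CO[Si](C)(C)C(C)(C)C)C[C@]2(C)[C@H]1C
F11 | step 15 | bis-silyl ester, O9,O12-bis(tert-butyldimethylsilyl) ether of 26 | CCCCC/C=C/C(C)=C/C=C/C(=O)O[C@@H]1CC[C@@H]2[C@@H](O[Si](C)(C)C(C)(C)C)C(=O)/C(=C(/C)CO[Si](C)(C)C(C)(C)C)C[C@]2(C)[C@H]1C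
F12 | step 16 | 9-hydroxy furan ester, desilylated 23 | CCCCC/C=C/C(C)=C/C=C/C(=O)O[C@@H]1CC[C@@H]2[C@@H](O)c3occ(C)c3C[C@]2(C)[C@H]1C
F13 | step 16 | 9-chloroacetate of F12 | CCCCC/C=C/C(C)=C/C=C/C(=O)O[C@@H]1CC[C@@H]2[C@@H](OC(=O)CCl)c3occ(C)c3C[C@]2(C)[C@H]1C
F14 | step 16 | chloroacetate keto enal (not isolated) | CCCCC/C=C/C(C)=C/C=C/C(=O)O[C@@H]1CC[C@@H]2[C@@H](OC(=O)CCl)C(=O)/C(=C(/C)C=O)C[C@]2(C)[C@H]1C
F15 | step 16 | 9-chloroacetate of 26 | CCCCC/C=C/C(C)=C/C=C/C(=O)O[C@@H]1CC[C@@H]2[C@@H](OC(=O)CCl)C(=O)/C(=C(/C)CO)C[C@]2(C)[C@H]1C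
A1 | alternative 1 | bicyclic 7,11(12)-diene with silyl ethers on O3 and O9 | C=C(C)C1=C[C@H](O[Si](C)(C)C(C)(C)C)[C@H]2CC[C@@H](O[Si](CC)(CC)CC)[C@H](C)[C@@]2(C)C1
A2 | alternative 1 | enyne precursor with C9 allylic silyl ether and but-2-ynyl chain on C5 | C=C[C@H](O[Si](C)(C)C(C)(C)C)[C@H]1CC[C@@H](O[Si](CC)(CC)CC)[C@H](C)[C@@]1(C)CC#CC
A3 | alternative 2 | cis-fused 3-methoxy-4,5-dimethyloctal-3-en-8-one | COC1=C(C)[C@@]2(C)CCC(=O)C[C@H]2CC1
A4 | alternative 2 | bridged tertiary alcohol, 1-methoxy-5,6-dimethyl-2-vinylbicyclo[2.2.2]oct-5-en-2-ol | CO[C@]12CC[C@H](C[C@@]1(O)C=C)C(C)=C2C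
A5 | alternative 3 | cis-fused 4,5-dimethyldecalin-3,8-dione | O=C1CC[C@@H]2CC(=O)CC[C@]2(C)[C@H]1C
A6 | alternative 3 | bis-enone, 4-methyl-4-(3-oxopent-4-en-2-yl)cyclohex-2-en-1-one | C=CC(=O)[C@H](C)[C@@]1(C)CCC(=O)C=C1
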